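The reading falls at 20 min, in a flask where the electrophile leaves its solid while the free base draws acid out of the protonated nucleophile, the nucleophile's resting state.

    electrophile + nucleophile → acid set free + target (k1 = 0.0268 /M/s)
    free base + target → over-reaction product (k2 = 0.0846 /M/s)
    solid electrophile ⇌ electrophile, rate k3*(cs3 - [electrophile]) while solid is left; crystals form when [electrophile] > cs3 (cs3 = 9.0 mM, k3 = 0.00264 /s)
    nucleophile + acid set free ⇌ protonated nucleophile, settled at all times (K4 = 36200 /M)
    acid set free + free base ⇌ salt of the base (K5 = 3.09 × 10⁶ /M, k5 = 3.36 /M/s)

solid electrophile 10 mM; free base 1.20 equiv; protonated nucleophile 1.30 equiv; time 20 min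

- part of the solid electrophile that has reacted (what has only dissolved counts as not reacted) at 20 min
- share of the unused nucleophile that is free and not bound as protonated nucleophile, at 20 min

- as a solid, counted per litre of solution: solid electrophile
- at the start none of the solid electrophile is in solution
- what has only dissolved of solid electrophile counts as not reacted
- run time (flask): 20 min

I count in fractions of the solid charged. Step 4 keeps acid set free at protonated nucleophile over 36200 /M times nucleophile. The equilibrium constant of step 5 times free base starts at 37000, so I drop its return. The fraction f of nucleophile freed then obeys f·df/dt = (k5/K4) × base left × protonated nucleophile left. With both held at their charges, f squared grows as ρt, where ρ, 2 k5/K4 times both equivalents, is the release constant 0.0174 /min. So f reaches 58.9%.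

Dissolved electrophile climbs towards 90.0% of the charge with time constant 6.31 min, which I treat as a lag, then a plateau. Integrating step 1 over the root of t gives c = 9.36%.

The weak link is the held charges. Taking each less half of f lowers ρ to 0.0101 /min and f to 45.0%, and c falls in proportion to 7.15%. Each reaction uses one nucleophile and returns an acid that binds another, so free nucleophile is f less twice c. That gives fr = 25.0%.

The forecast says 6.3% and 27.5%, holding that “the slow first step converts only about 0.6 mM”; my c stands higher and my fr lower.

The flask gives 5.96% and 27.7%. Of their turnover up to 20 min, dissolution of the solid electrophile has half behind it by 4.35 min, and uptake of acid by free base has 46% behind it by 4.00 min. Step 1 reaches its halfway mark later, at 13.2 min. At 2.00 min the release constant gives 18.7%, and this flask reads 15.9% free nucleophile. With one setting moved and the rest held, the answer to c has moved by 5 points at 7.31 min or 30.6 min, or at 4.57 equiv of free base.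

For the neighbour flask with 4.80 equiv of free base, ρ is 0.0695 /min. The same correction gives f = 81.6%, so c = 13.0% and fr = 47.6%. That flask computes to 11.2% and 54.0%.

The constants used here were set for the occasion, and the outcome is calculated.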